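**Retrosynthetic overview**
1. Target 29 ← C14 acetylation ← Sharpless epoxidation of C1=C10 ← desilylation of the ten-membered triene lactone 26 (epoxide made last).
2. 26 ← C3–C4 bond by one-pot hydroboration / Pd-catalysed intramolecular B-alkyl Suzuki–Miyaura coupling of the seco alkenyl iodide/diene 24 (the ten-membered ring closes here).
3. 24 ← Mitsunobu methacrylation with inversion at C8 ← Zn Barbier union (C7–C8, gives the α-methylene lactone, sets C7 and C8) of bromobutenolide 10 with dienal 20.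
4. 10 ← acrolein, propynyl Grignard, 2-(bromomethyl)acrylic acid (Sharpless kinetic resolution sets C6; Red-Al/I2 sets the Z C4=C5; RCM makes the butenolide). 20 ← propargyl alcohol, vinyl Grignard, vinyl-BF3K (Cu-catalysed anti-carbomagnesiation sets the C1=C10 geometry).
5. Ring order: butenolide → trans-fused α-methylene-γ-lactone → ten-membered carbocycle → epoxide.

Assumption: atoms are named by germacrane numbering (C1–C10 ring, C11–C13 methylene lactone, C14 = CH2O on C10, C15 = CH3 on C4); CIP letters of some intermediates differ from the target for the same spatial arrangement because iodine at C4 changes priorities.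

**Steps**

Step 1
Reactants: 1 prop-2-enal (acrolein); 2 prop-1-yn-1-ylmagnesium bromide
Product: 3 rac-hex-1-en-4-yn-3-ol
Conditions: THF, −78 to 0 °C; then H2O
Reagents that add atoms: none
Why: Grignard 1,2-addition of the alkynyl nucleophile to the enal carbonyl gives the racemic alkynyl vinyl carbinol (C4–C7 plus C15).

Step 2
Reactants: 3 rac-hex-1-en-4-yn-3-ol
Product: 4 (3S)-hex-1-en-4-yn-3-ol
Conditions: Ti(OiPr)4 (10 mol %), L-(+)-DIPT (15 mol %), TBHP (0.6 equiv, decane), 4 Å MS, CH2Cl2, −20 °C, to about 55 % conversion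
Reagents that add atoms: none
Why: Sharpless kinetic resolution, in which the L-(+)-tartrate catalyst epoxidises the vinyl group of the 3R enantiomer much faster, so the 3S alcohol (the future C6 configuration) is recovered.

Step 3
Reactants: 4 (3S)-hex-1-en-4-yn-3-ol
Product: 6 (3S,4Z)-5-iodohexa-1,4-dien-3-ol, via cyclic vinylalanate 5 (not isolated)
Conditions: NaAlH2(OCH2CH2OCH3)2, THF, 0 °C to rt; then I2, −78 to 0 °C
Reagents that add atoms: iodine, II
Why: Hydroxyl-directed trans-hydroalumination of the propargylic alcohol puts aluminium on the distal alkyne carbon cis to the carbinol, and iodinolysis with retention gives the Z alkenyl iodide (I cis to C6), which fixes the C4=C5 geometry.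

Step 4
Reactants: 7 2-(bromomethyl)prop-2-enoic acid
Product: 8 2-(bromomethyl)prop-2-enoyl chloride
Conditions: (COCl)2, DMF (cat.), CH2Cl2, 0 °C to rt; used crude
Reagents that add atoms: oxalyl chloride, ClC(=O)C(Cl)=O
Why: Vilsmeier-type acid chloride formation gives an acylating agent that needs no nucleophilic catalyst, which protects the allylic bromide.

Step 5
Reactants: 6 (3S,4Z)-5-iodohexa-1,4-dien-3-ol; 8 2-(bromomethyl)prop-2-enoyl chloride
Product: 9 (3S,4Z)-5-iodohexa-1,4-dien-3-yl 2-(bromomethyl)prop-2-enoate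
Conditions: 2,6-lutidine, CH2Cl2, −30 to 0 °C
Reagents that add atoms: none
Why: O-acylation of the secondary alcohol with a hindered, non-nucleophilic base leaves the stereocentre and the allylic bromide untouched.

Step 6
Reactants: 9 (3S,4Z)-5-iodohexa-1,4-dien-3-yl 2-(bromomethyl)prop-2-enoate
Product: 10 (5S)-3-(bromomethyl)-5-[(1Z)-2-iodoprop-1-en-1-yl]furan-2(5H)-one
Conditions: second-generation Grubbs catalyst RuCl2(PCy3)(SIMes)(=CHPh) (5 mol %), toluene, 80 °C, Ar sparge
Reagents that add atoms: none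
Why: Ring-closing metathesis between the vinyl group and the 1,1-disubstituted acrylate closes the butenolide (C7=C11) with loss of ethene, while the trisubstituted alkenyl iodide is too hindered and electron-poor to take part.

Step 7
Reactants: 11 prop-2-yn-1-ol; 12 ethenylmagnesium bromide (3 equiv)
Product: 14 (2Z)-2-(iodomethylidene)but-3-en-1-ol, via oxamagnesacycle 13 (not isolated)
Conditions: CuI (10 mol %), THF, −10 °C to rt; then I2, −40 to 0 °C; then H2O
Reagents that add atoms: iodine, II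
Why: Copper-catalysed anti-carbomagnesiation of the propargylic alkoxide (Duboudin reaction) puts the vinyl group on C10 and magnesium on C1 in a five-membered chelate cis to the CH2O group, and iodinolysis with retention fixes the C1=C10 geometry (I, later C2, cis to C14).

Step 8
Reactants: 14 (2Z)-2-(iodomethylidene)but-3-en-1-ol
Product: 15 tert-butyl{[(2Z)-2-(iodomethylidene)but-3-en-1-yl]oxy}dimethylsilane
Conditions: TBSCl, imidazole, DMF, 0 °C to rt
Reagents that add atoms: tert-butyldimethylsilyl chloride, CC(C)(C)[Si](C)(C)Cl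
Why: Standard silylation protects the C14 hydroxyl through the organometallic steps.

Step 9
Reactants: 15 tert-butyl{[(2Z)-2-(iodomethylidene)but-3-en-1-yl]oxy}dimethylsilane
Product: 17 (3Z)-3-({[tert-butyl(dimethyl)silyl]oxy}methyl)-4-iodobut-3-en-1-ol, via B-alkyl-9-BBN 16 (not isolated)
Conditions: 9-BBN (1.1 equiv), THF, 0 °C to rt; then NaOH, H2O2, 0 °C
Reagents that add atoms: hydrogen peroxide, OO
Why: Hydroboration–oxidation, in which the bulky borane adds anti-Markovnikov to the unhindered terminal vinyl group only (the iodoalkene is inert), gives the C8 primary alcohol.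

Step 10
Reactants: 17 (3Z)-3-({[tert-butyl(dimethyl)silyl]oxy}methyl)-4-iodobut-3-en-1-ol; 18 potassium ethenyltrifluoroborate
Product: 19 (3Z)-3-({[tert-butyl(dimethyl)silyl]oxy}methyl)hexa-3,5-dien-1-ol
Conditions: PdCl2(dppf) (3 mol %), Cs2CO3 (3 equiv), THF/H2O 9:1, 65 °C
Reagents that add atoms: none
Why: Suzuki–Miyaura vinylation of the alkenyl iodide proceeds with retention, so C2 ends cis to C14 and trans to C9.

Step 11
Reactants: 19 (3Z)-3-({[tert-butyl(dimethyl)silyl]oxy}methyl)hexa-3,5-dien-1-ol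
Product: 20 (3Z)-3-({[tert-butyl(dimethyl)silyl]oxy}methyl)hexa-3,5-dienal
Conditions: Dess–Martin periodinane, NaHCO3, CH2Cl2, 0 °C; filtered and used at once
Reagents that add atoms: none
Why: Buffered Dess–Martin oxidation gives the β,γ-unsaturated aldehyde without base that would move the alkene into conjugation.

Step 12
Reactants: 10 (5S)-3-(bromomethyl)-5-[(1Z)-2-iodoprop-1-en-1-yl]furan-2(5H)-one; 20 (3Z)-3-({[tert-butyl(dimethyl)silyl]oxy}methyl)hexa-3,5-dienal
Product: 22 (4R,5S)-4-[(1S,3Z)-3-({[tert-butyl(dimethyl)silyl]oxy}methyl)-1-hydroxyhexa-3,5-dien-1-yl]-5-[(1Z)-2-iodoprop-1-en-1-yl]-3-methylideneoxolan-2-one, via allylzinc bromide 21 (not isolated)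
Conditions: Zn (5 equiv), THF/sat. aq NH4Cl 5:1, 0 °C to rt
Reagents that add atoms: none
Why: Barbier allylation with allylic transposition, in which the allylzinc adds through a chair transition state on the butenolide face anti to the C6 alkenyl group (trans C6/C7) with the aldehyde chain equatorial, gives the exo-methylene lactone and the 8S carbinol (C7/C8 anti).

Step 13
Reactants: 22 the 8S alcohol from step 12; 23 2-methylprop-2-enoic acid (methacrylic acid)
Product: 24 (1R,3Z)-3-({[tert-butyl(dimethyl)silyl]oxy}methyl)-1-{(2S,3R)-2-[(1Z)-2-iodoprop-1-en-1-yl]-4-methylidene-5-oxooxolan-3-yl}hexa-3,5-dien-1-yl 2-methylprop-2-enoate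
Conditions: PPh3, DIAD, THF, 0 °C to rt
Reagents that add atoms: none
Why: Mitsunobu esterification, in which methacrylate displaces the alkoxyphosphonium by SN2, inverts C8 from S to the required R and installs the ester in one operation.

Step 14
Reactants: 24 the seco methacrylate from step 13
Product: 26 (6R,7R,8R)-14-[(tert-butyldimethylsilyl)oxy]-8-(methacryloyloxy)germacra-1(10),4,11(13)-trien-12,6-olide (C1=C10 with C2 cis to C14, CIP Z; C4=C5 Z), via B-alkyl-9-BBN 25 (not isolated)
Conditions: 9-BBN (1.15 equiv), THF, 0 °C to rt, 3 h; then syringe-pump addition over 10 h to PdCl2(dppf) (15 mol %), AsPh3 (30 mol %), Cs2CO3 (3 equiv), degassed DMF/THF/H2O, 25 °C, final 1 mM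
Reagents that add atoms: none
Why: Proposed new method: one-pot chemoselective hydroboration / ten-membered-ring-closing B-alkyl Suzuki–Miyaura coupling, in which 9-BBN adds only to the terminal CH2 of the diene (far faster than to the two electron-poor 1,1-disubstituted enoates or the trisubstituted alkenes), zerovalent palladium inserts into the Z alkenyl C4–I bond with retention, the hydroxo-borate transfers the primary C3 alkyl group, and reductive elimination forms C3–C4, with the trans-fused lactone, the Z alkenyl iodide and the C1=C10 alkene holding the two termini close; the closest known reaction type is the intramolecular B-alkyl Suzuki–Miyaura macrocyclisation, established for other ring sizes but not for a ten-membered 1(10),4-germacradiene carrying enoate acceptors.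

Step 15
Reactants: 26 the silyl-protected macrocycle
Product: 27 (6R,7R,8R)-14-hydroxy-8-(methacryloyloxy)germacra-1(10),4,11(13)-trien-12,6-olide (same alkene geometries)
Conditions: HF·pyridine, pyridine, THF, 0 °C to rt
Reagents that add atoms: none
Why: Buffered fluoride desilylation frees the primary allylic alcohol without touching the two Michael acceptors.

Step 16
Reactants: 27 the macrocyclic allylic alcohol
Product: 28 (1R,4Z,6R,7R,8R,10S)-1,10-epoxy-14-hydroxy-8-(methacryloyloxy)germacra-4,11(13)-dien-12,6-olide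
Conditions: Ti(OiPr)4 (20 mol %), L-(+)-DET (28 mol %), TBHP (2 equiv, decane), 4 Å MS, CH2Cl2, −20 °C
Reagents that add atoms: tert-butyl hydroperoxide, CC(C)(C)OO
Why: Sharpless asymmetric epoxidation, in which the L-(+)-tartrate titanium catalyst delivers oxygen to the allylic-alcohol face that gives 10S, and the trans arrangement of C9 and C2 on the alkene then fixes 1R; this is expected to be the exposed outer face of the ring alkene, and the enoates and the non-allylic C4=C5 alkene do not react.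

Step 17
Reactants: 28 the epoxy alcohol
Product: 29 (1R,4Z,6R,7R,8R,10S)-14-acetoxy-1,10-epoxy-8-(methacryloyloxy)germacra-4,11(13)-dien-12,6-olide (target CNP0150481.2)
Conditions: Ac2O, pyridine, CH2Cl2, 0 °C to rt
Reagents that add atoms: acetic anhydride, CC(=O)OC(C)=O
Why: Acetylation of the only free (primary) hydroxyl completes the target without affecting any stereocentre.

**Compound list**
1 | prop-2-enal (acrolein) | C=CC=O | starting material
2 | prop-1-yn-1-ylmagnesium bromide | CC#C[Mg]Br | starting material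
3 | rac-hex-1-en-4-yn-3-ol | CC#CC(O)C=C | intermediate
4 | (3S)-hex-1-en-4-yn-3-ol | CC#C[C@H](C=C)O | intermediate
5 | sodium (5S)-5-ethenyl-2,2-bis(2-methoxyethoxy)-3-methyl-2,5-dihydro-1,2-oxaluminol-2-uide (cyclic vinylalanate) | [Na+].CC1=C[C@H](C=C)O[Al-]1(OCCOC)OCCOC | intermediate (not isolated)
6 | (3S,4Z)-5-iodohexa-1,4-dien-3-ol | I/C(C)=C\[C@H](C=C)O | intermediate
7 | 2-(bromomethyl)prop-2-enoic acid | C=C(CBr)C(=O)O | starting material
8 | 2-(bromomethyl)prop-2-enoyl chloride | C=C(CBr)C(=O)Cl | intermediate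
9 | (3S,4Z)-5-iodohexa-1,4-dien-3-yl 2-(bromomethyl)prop-2-enoate | I/C(C)=C\[C@H](C=C)OC(=O)C(=C)CBr | intermediate
10 | (5S)-3-(bromomethyl)-5-[(1Z)-2-iodoprop-1-en-1-yl]furan-2(5H)-one | I/C(C)=C\[C@H]1OC(=O)C(CBr)=C1 | intermediate
11 | prop-2-yn-1-ol | C#CCO | starting material
12 | ethenylmagnesium bromide | C=C[Mg]Br | starting material
13 | 4-ethenyl-2,5-dihydro-1,2-oxamagnesole (chelated alkenylmagnesium alkoxide) | C=CC1=C[Mg]OC1 | intermediate (not isolated)
14 | (2Z)-2-(iodomethylidene)but-3-en-1-ol | OC/C(C=C)=C\I | intermediate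
15 | tert-butyl{[(2Z)-2-(iodomethylidene)but-3-en-1-yl]oxy}dimethylsilane | CC(C)(C)[Si](C)(C)OC/C(C=C)=C\I | intermediate
16 | 9-[(3Z)-3-({[tert-butyl(dimethyl)silyl]oxy}methyl)-4-iodobut-3-en-1-yl]-9-borabicyclo[3.3.1]nonane | CC(C)(C)[Si](C)(C)OC/C(CCB1C2CCCC1CCC2)=C\I | intermediate (not isolated)
17 | (3Z)-3-({[tert-butyl(dimethyl)silyl]oxy}methyl)-4-iodobut-3-en-1-ol | CC(C)(C)[Si](C)(C)OC/C(CCO)=C\I | intermediate
18 | potassium ethenyltrifluoroborate | [K+].C=C[B-](F)(F)F | starting material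
19 | (3Z)-3-({[tert-butyl(dimethyl)silyl]oxy}methyl)hexa-3,5-dien-1-ol | CC(C)(C)[Si](C)(C)OC/C(CCO)=C\C=C | intermediate
20 | (3Z)-3-({[tert-butyl(dimethyl)silyl]oxy}methyl)hexa-3,5-dienal | CC(C)(C)[Si](C)(C)OC/C(CC=O)=C\C=C | intermediate
21 | bromo({(5S)-5-[(1Z)-2-iodoprop-1-en-1-yl]-2-oxo-2,5-dihydrofuran-3-yl}methyl)zinc | I/C(C)=C\[C@H]1OC(=O)C(C[Zn]Br)=C1 | intermediate (not isolated)
22 | (4R,5S)-4-[(1S,3Z)-3-({[tert-butyl(dimethyl)silyl]oxy}methyl)-1-hydroxyhexa-3,5-dien-1-yl]-5-[(1Z)-2-iodoprop-1-en-1-yl]-3-methylideneoxolan-2-one | O[C@@H](C/C(CO[Si](C)(C)C(C)(C)C)=C/C=C)[C@H]1C(=C)C(=O)O[C@@H]1/C=C(C)\I | intermediate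
23 | 2-methylprop-2-enoic acid (methacrylic acid) | C=C(C)C(=O)O | starting material
24 | (1R,3Z)-3-({[tert-butyl(dimethyl)silyl]oxy}methyl)-1-{(2S,3R)-2-[(1Z)-2-iodoprop-1-en-1-yl]-4-methylidene-5-oxooxolan-3-yl}hexa-3,5-dien-1-yl 2-methylprop-2-enoate | C=C(C)C(=O)O[C@H](C/C(CO[Si](C)(C)C(C)(C)C)=C/C=C)[C@H]1C(=C)C(=O)O[C@@H]1/C=C(C)\I | intermediate
25 | (1R,3Z)-6-(9-borabicyclo[3.3.1]nonan-9-yl)-3-({[tert-butyl(dimethyl)silyl]oxy}methyl)-1-{(2S,3R)-2-[(1Z)-2-iodoprop-1-en-1-yl]-4-methylidene-5-oxooxolan-3-yl}hex-3-en-1-yl 2-methylprop-2-enoate | C=C(C)C(=O)O[C@H](C/C(CO[Si](C)(C)C(C)(C)C)=C/CCB1C2CCCC1CCC2)[C@H]1C(=C)C(=O)O[C@@H]1/C=C(C)\I | intermediate (not isolated)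
26 | (6R,7R,8R)-14-[(tert-butyldimethylsilyl)oxy]-8-(methacryloyloxy)germacra-1(10),4,11(13)-trien-12,6-olide; C1=C10 CIP Z (C2 cis to C14), C4=C5 Z | C=C(C)C(=O)O[C@@H]1C/C(CO[Si](C)(C)C(C)(C)C)=C/CC/C(C)=C\[C@H]2OC(=O)C(=C)[C@@H]21 | intermediate
27 | (6R,7R,8R)-14-hydroxy-8-(methacryloyloxy)germacra-1(10),4,11(13)-trien-12,6-olide; same alkene geometries | C=C(C)C(=O)O[C@@H]1C/C(CO)=C/CC/C(C)=C\[C@H]2OC(=O)C(=C)[C@@H]21 | intermediate
28 | (1R,4Z,6R,7R,8R,10S)-1,10-epoxy-14-hydroxy-8-(methacryloyloxy)germacra-4,11(13)-dien-12,6-olide | C=C(C)C(=O)O[C@@H]1C[C@@]2(CO)O[C@@H]2CC/C(C)=C\[C@H]2OC(=O)C(=C)[C@@H]21 | intermediate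
29 | (1R,4Z,6R,7R,8R,10S)-14-acetoxy-1,10-epoxy-8-(methacryloyloxy)germacra-4,11(13)-dien-12,6-olide (CNP0150481.2) | C=C(C)C(=O)O[C@@H]1C[C@@]2(COC(C)=O)O[C@@H]2CC/C(C)=C\[C@H]2OC(=O)C(=C)[C@@H]21 | target

**Step count and risks**

Total step count: 17. Longest linear sequence: 11 steps (1, 2, 3, 5, 6, then 12–17; the branch 7–11 then 12–17 is equally long).

Most likely to fail, first: step 14, the proposed new macrocyclisation. The risks are slow attack of 9-BBN on the two enoates, Heck-type side reactions of the alkenylpalladium with the exo-methylene group, and ring strain. The fallback uses known chemistry and reverses the order of the two C–C bond formations; it sets out from 19 and 6 and comes back at 26. Hydroboration of 19 with 9-BBN gives the homoallylic borane F1, which is coupled intermolecularly with 6 (PdCl2(dppf), AsPh3, Cs2CO3, DMF/THF/H2O) to give the triene diol F2. TEMPO/PhI(OAc)2 oxidises only the primary alcohol and gives the hydroxy aldehyde F3. Acylation with 8 and 2,6-lutidine gives the bromomethylacrylate F4. Ring-closing metathesis with the second-generation Grubbs catalyst RuCl2(PCy3)(SIMes)(=CHPh) gives the bromobutenolide aldehyde F5. Zn in THF/aq NH4Cl at 2 mM forms the allylzinc bromide F6, which closes the ten-membered ring by intramolecular Barbier allylation to the macrocyclic 8S alcohol F7. Mitsunobu esterification of F7 with 23, as in step 13, returns to 26; if the 8R epimer forms instead, direct acylation with 23 gives 26.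

Second: step 13, the Mitsunobu inversion, where elimination towards the conjugated triene can compete. The fallback sets out from 22 and comes back at 24. Dess–Martin oxidation (NaHCO3, 0 °C) gives the C8 ketone F8. Reduction with catecholborane and (S)-2-methyl-CBS-oxazaborolidine at −78 °C, which treats the branched C7 side as the large group, gives the 8R alcohol F9. Esterification of F9 with 23 (EDC·HCl, DMAP, CH2Cl2, 0 °C) gives 24.

Third: step 7, because vinyl Grignard reagents are poorer partners than alkyl or allyl ones in the copper-catalysed carbomagnesiation. The fallback sets out from 11 and comes back at 17. Allylmagnesium bromide with CuI adds in the same anti sense through the oxamagnesacycle F10, and I2 then gives the allyl iodo alcohol F11. TBSCl/imidazole gives the silyl ether F12. OsO4 (cat.)/NaIO4/2,6-lutidine cleaves only the terminal alkene and gives the iodo aldehyde F13. NaBH4 reduction of F13 gives 17.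

**Further compounds**
F1 | step 14 | (3Z)-6-(9-borabicyclo[3.3.1]nonan-9-yl)-3-({[tert-butyl(dimethyl)silyl]oxy}methyl)hex-3-en-1-ol | CC(C)(C)[Si](C)(C)OC/C(CCO)=C\CCB1C2CCCC1CCC2
F2 | step 14 | (3Z,7Z,9S)-3-({[tert-butyl(dimethyl)silyl]oxy}methyl)-7-methylundeca-3,7,10-triene-1,9-diol | CC(C)(C)[Si](C)(C)OC/C(CCO)=C\CC/C(C)=C\[C@H](C=C)O
F3 | step 14 | (3Z,7Z,9S)-3-({[tert-butyl(dimethyl)silyl]oxy}methyl)-9-hydroxy-7-methylundeca-3,7,10-trienal | CC(C)(C)[Si](C)(C)OC/C(CC=O)=C\CC/C(C)=C\[C@H](C=C)O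
F4 | step 14 | (3S,4Z,8Z)-9-({[tert-butyl(dimethyl)silyl]oxy}methyl)-5-methyl-11-oxoundeca-1,4,8-trien-3-yl 2-(bromomethyl)prop-2-enoate | CC(C)(C)[Si](C)(C)OC/C(CC=O)=C\CC/C(C)=C\[C@H](C=C)OC(=O)C(=C)CBr
F5 | step 14 | (3Z,7Z)-8-[(2R)-4-(bromomethyl)-5-oxo-2,5-dihydrofuran-2-yl]-3-({[tert-butyl(dimethyl)silyl]oxy}methyl)-7-methylocta-3,7-dienal | CC(C)(C)[Si](C)(C)OC/C(CC=O)=C\CC/C(C)=C\[C@H]1OC(=O)C(CBr)=C1
F6 | step 14 | allylzinc bromide of F5 (ZnBr in place of Br on the butenolide CH2) | CC(C)(C)[Si](C)(C)OC/C(CC=O)=C\CC/C(C)=C\[C@H]1OC(=O)C(C[Zn]Br)=C1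
F7 | step 14 | (6R,7R,8S)-14-[(tert-butyldimethylsilyl)oxy]-8-hydroxygermacra-1(10),4,11(13)-trien-12,6-olide (alkene geometries as in 26) | O[C@H]1C/C(CO[Si](C)(C)C(C)(C)C)=C/CC/C(C)=C\[C@H]2OC(=O)C(=C)[C@@H]21
F8 | step 13 | (4S,5S)-4-[(3Z)-3-({[tert-butyl(dimethyl)silyl]oxy}methyl)hexa-3,5-dienoyl]-5-[(1Z)-2-iodoprop-1-en-1-yl]-3-methylideneoxolan-2-one | O=C(C/C(CO[Si](C)(C)C(C)(C)C)=C/C=C)[C@H]1C(=C)C(=O)O[C@@H]1/C=C(C)\I
F9 | step 13 | (4R,5S)-4-[(1R,3Z)-3-({[tert-butyl(dimethyl)silyl]oxy}methyl)-1-hydroxyhexa-3,5-dien-1-yl]-5-[(1Z)-2-iodoprop-1-en-1-yl]-3-methylideneoxolan-2-one | O[C@H](C/C(CO[Si](C)(C)C(C)(C)C)=C/C=C)[C@H]1C(=C)C(=O)O[C@@H]1/C=C(C)\I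
F10 | step 7 | 4-(prop-2-en-1-yl)-2,5-dihydro-1,2-oxamagnesole | C=CCC1=C[Mg]OC1
F11 | step 7 | (2Z)-2-(iodomethylidene)pent-4-en-1-ol | OC/C(CC=C)=C\I
F12 | step 7 | tert-butyl{[(2Z)-2-(iodomethylidene)pent-4-en-1-yl]oxy}dimethylsilane | CC(C)(C)[Si](C)(C)OC/C(CC=C)=C\I
F13 | step 7 | (3Z)-3-({[tert-butyl(dimethyl)silyl]oxy}methyl)-4-iodobut-3-enal | CC(C)(C)[Si](C)(C)OC/C(CC=O)=C\I
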